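One constant I can read from the runs is the first-order constant of the larch run. Integrating d[product]/dt = k([starting material] charged − [product]) makes the fraction formed one minus exp(−kt), and the last larch reading gives k = 0.0452 h⁻¹. That law holds no concentration, so it gives 49.2 % at 15 h for autumn and for noon alike.

| setting | maple | oak | birch | larch | autumn | noon |
|---|---|---|---|---|---|---|
| starting material | 0.32 M | 0.51 M | 0.85 M | 0.36 M | 0.80 M | 0.36 M |
| partner | 0.396 M | 0.396 M | 0.396 M | 0.41 M | 0.600 M | 0.396 M |
| free catalyst | 7.2 mM | 7.2 mM | 7.2 mM | 7.2 mM | 7.2 mM | 7.2 mM |
| second catalyst | 36 mM | 36 mM | 36 mM | 36 mM | 36 mM | 36 mM |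
| added ligand | 4.4 mM | 4.4 mM | 4.4 mM | 4.4 mM | 4.4 mM | 4.4 mM |
| remark | run made earlier | run made earlier | run made earlier | run made earlier |  |  |
| time |  |  |  |  | 15 h | 15 h |

| run | time / h | product / % |
|---|---|---|
| maple | 4.00 | 12.5 |
| maple | 8.00 | 27.4 |
| maple | 12.0 | 42.6 |
| maple | 15.0 | 47.1 |
| oak | 4.00 | 13.3 |
| oak | 8.00 | 27.8 |
| oak | 12.0 | 39.5 |
| oak | 15.0 | 44.1 |
| birch | 2.00 | 3.3 |
| birch | 5.00 | 15.6 |
| birch | 10.0 | 28.9 |
| birch | 15.0 | 36.6 |
| larch | 2.00 | 5.4 |
| larch | 5.00 | 17.5 |
| larch | 10.0 | 36.2 |
| larch | 15.0 | 49.2 |

(each reading ± 1 percentage point)

- the analysis behind the earlier runs scatters by 1 percentage point, standard deviation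

* the winner by amount of product, in percent of the starting material charged; "neither" if no more than 2 percentage points parts them (autumn / noon / neither)
* how much product is there at the end, in percent of the starting material charged: autumn
* how much product is there at the end, in percent of the starting material charged: noon

I turn the question round: what would have to differ for one flask to win by more than 2 percentage points? The last birch reading, 36.6 %, is lower than the last readings of the other runs, so I assume one partner per product and compare what each run has over. Autumn's [partner] charged, less the product the law demands, is 0.206 M. This difference is the spare partner.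

The last readings give a spare of 0.0849 M for birch and 0.233 M for larch, where 49.2 % was read, so the larch spare is larger and so is its last reading. For noon the law gives a spare of 0.219 M, which is larger than autumn's. Birch and larch differ in both charges, so the slope between them is a rough measure, but on it that gap is worth about 1.1 points, less than the margin. I therefore commit to neither, with both flasks near 49.2 %.

The forecast says 44 % for autumn and 48 % for noon: “Noon probably wins narrowly”.

The flask gives neither: autumn 48.0 %, noon 47.4 %, with autumn ahead, against the sign of my gap but inside the margin.

    starting material + free catalyst ⇌ free catalyst + intermediate (K = 2.70, k = 12.9 L mol⁻¹ h⁻¹)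
    partner + second catalyst + intermediate → second catalyst + product (k = 27.7 L² mol⁻² h⁻¹)
    partner → decomposed reagent (k = 0.0200 h⁻¹)
    free catalyst + added ligand ⇌ idle complex (K = 330 L mol⁻¹, k = 20.2 L mol⁻¹ h⁻¹)

At 15 h neither flask has come to rest: autumn still holds 38.3 % of its starting material and 19.9 % of its partner, noon 38.7 % and 37.2 %. At 150 h partner stands at 0 % in autumn and 0 % in noon, and product has reached 61.0 % and 77.0 %, a gap of 16 points. Reckoned from these products, the spare is 0.112 M and 0.119 M, and the decomposed reagent stands at 0.112 M and 0.119 M. For a flask like autumn but with 0.15 M of partner, the spare reckons to −0.244 M; there partner is the limiting reagent, its charge allows 18.7 %, and that flask gives 16.0 %.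

(The numbers in the tables stem from a simulated flask with made-up constants; the scatter is artificial.)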